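**Retrosynthetic overview**

1. Labels: ring A is the methoxy arene (a1 carries the 2-oxoheptyl chain, a3 the OMe, a5 the diaryl ether oxygen, a6 the depsidone carbonyl carbon); ring B is the other arene (b1 ester oxygen, b3 OH, b4 lactone carbonyl, b5 benzylic CH2, b6 ether oxygen). The route rests on one feature: the ether oxygen and the carboxyl carbon sit on the neighbouring carbons a5 and a6, with a6 next to the substituted carbon a1. This is the pattern left by adding an oxygen nucleophile and a carbon electrophile across an a5–a6 aryne that an oxygen substituent on a1 polarises.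
2. Key disconnection: the C(a5)–O and C(a6)–CO2 bonds are made together from the b6 phenoxide of the ring B spirolactone, 5-methoxy-3-(methoxymethoxy)benzyne and CO2. The a1 oxygen that steers the aryne is later converted to a triflate and exchanged for the 2-oxoheptyl chain by a palladium-catalysed tin enolate coupling.
3. Ring B phenol: methyl orsellinate is protected (MOM on the b1 oxygen, benzyl on the b3 oxygen), laterally lithiated and acylated with (R)-6-methyl-δ-valerolactone made from (R)-propylene oxide. Acid closes the spiro acyl ketal under thermodynamic control; bromination at b6, borylation and oxidation free the b6 hydroxyl.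
4. Aryne precursor: 5-methoxyresorcinol, mono-MOM ether, carbamate-directed ortho-silylation, then silyl triflate.
5. Ring order: the tetrahydropyranone building block first, then the isochromanone lactone ring together with the spiro centre, then (after the key step, which closes no ring) the seven-membered dioxepinone ring by lactonisation onto the b1 oxygen. Rings A and B are aromatic from the start.

Key step: step 13

Assumption: the (S) spiro centre of the target is the epimer favoured at equilibrium beside an (R) methyl-bearing carbon (lactone oxygen axial on the tetrahydropyran chair, methyl equatorial), so it is set by acid equilibration and not by a kinetic step.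

**Route**

Step 1
Reactants: 1 (R)-propylene oxide; 2 ethyl propiolate
Product: 4 ethyl (R)-5-hydroxyhex-2-ynoate, via lithium acetylide 3 (not isolated)
Conditions: n-BuLi, THF, −78 °C; BF3·OEt2; then 1, −78 °C; H2O
Reagents that add atoms: butyllithium, [Li]CCCC (lithium of 3 only)
Why: BF3-assisted SN2 opening of the epoxide by the lithium acetylide takes place at the unsubstituted CH2, so the (R) carbinol centre is carried over unchanged from 1.

Step 2
Reactants: 4 ethyl (R)-5-hydroxyhex-2-ynoate
Product: 6 (R)-6-methyltetrahydro-2H-pyran-2-one, via ethyl (R)-5-hydroxyhexanoate 5 (not isolated)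
Conditions: H2 (1 atm), 10% Pd/C, EtOAc, rt; filter; TsOH·H2O (cat.), toluene, 60 °C
Reagents that add atoms: none
Why: Catalytic hydrogenation saturates the alkyne and acid-catalysed lactonisation of the δ-hydroxy ester closes the six-membered lactone with loss of ethanol, the stereocentre being a spectator.

Step 3
Reactants: 7 methyl orsellinate
Product: 8 methyl 2-hydroxy-4-(methoxymethoxy)-6-methylbenzoate
Conditions: MOMCl (1.05 equiv), i-Pr2NEt, CH2Cl2, 0 °C
Reagents that add atoms: chloromethyl methyl ether, COCCl
Why: Williamson-type O-alkylation should go to the para hydroxyl because the ortho hydroxyl is tied up in a hydrogen bond to the ester carbonyl.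

Step 4
Reactants: 8 methyl 2-hydroxy-4-(methoxymethoxy)-6-methylbenzoate
Product: 9 methyl 2-(benzyloxy)-4-(methoxymethoxy)-6-methylbenzoate
Conditions: BnBr, K2CO3, DMF, 60 °C
Reagents that add atoms: benzyl bromide, BrCc1ccccc1
Why: Williamson etherification of the remaining chelated phenol under more forcing conditions, with the MOM ether and ester inert to carbonate.

Step 5
Reactants: 9 methyl 2-(benzyloxy)-4-(methoxymethoxy)-6-methylbenzoate; 6 (R)-6-methyltetrahydro-2H-pyran-2-one
Product: 11 methyl 2-(benzyloxy)-6-[(6R)-6-hydroxy-2-oxoheptyl]-4-(methoxymethoxy)benzoate (in equilibrium with its cyclic hemiketal), via lithiated toluate 10 (not isolated)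
Conditions: LDA, THF, −78 °C; then 6, −78 °C; AcOH, −78 °C
Reagents that add atoms: lithium diisopropylamide, [Li]N(C(C)C)C(C)C (lithium of 10 only)
Why: Lateral lithiation of the ortho-toluate and acylation by the lactone stop after one addition because the cyclic lactolate persists at low temperature, and the carbinol centre from 6 is not touched.

Step 6
Reactants: 11 methyl 2-(benzyloxy)-6-[(6R)-6-hydroxy-2-oxoheptyl]-4-(methoxymethoxy)benzoate
Product: 12 (3S,6'R)-8-(benzyloxy)-6-(methoxymethoxy)-6'-methylspiro[isochromane-3,2'-oxan]-1-one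
Conditions: CSA (cat.), 4 Å MS, CH2Cl2, rt
Reagents that add atoms: none
Why: Acid-catalysed hemiketalisation and lactonisation (intramolecular acyl ketal formation with loss of methanol) close the isochromanone ring, and because the acyl ketal ionises reversibly the spiro centre should settle under thermodynamic control as the (S) epimer, with the lactone oxygen axial on the tetrahydropyran chair (anomeric effect) and the methyl group of the (R) centre equatorial.

Step 7
Reactants: 12 the spirolactone
Product: 13 (3S,6'R)-8-(benzyloxy)-5-bromo-6-(methoxymethoxy)-6'-methylspiro[isochromane-3,2'-oxan]-1-one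
Conditions: NBS, MeCN, 0 °C
Reagents that add atoms: N-bromosuccinimide, O=C1CCC(=O)N1Br
Why: Electrophilic aromatic bromination should go to b6 (para to the benzyloxy group, ortho to the MOM ether), since the only other free position, b2, is crowded between two alkoxy groups.

Step 8
Reactants: 13 the b6 bromide
Product: 15 (3S,6'R)-8-(benzyloxy)-5-hydroxy-6-(methoxymethoxy)-6'-methylspiro[isochromane-3,2'-oxan]-1-one (ring B phenol), via aryl boronate 14 (not isolated)
Conditions: B2pin2, Pd(OAc)2, SPhos, KOAc, dioxane, 90 °C; then Me3NO, THF, 50 °C; H2O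
Reagents that add atoms: bis(pinacolato)diboron, CC1(C)OB(OC1(C)C)B1OC(C)(C)C(C)(C)O1 (boryl group of 14 only); trimethylamine N-oxide, C[N+](C)(C)[O-]
Why: Miyaura borylation with a bulky biarylphosphine copes with the di-ortho-substituted bromide, and amine N-oxide oxidation of the C–B bond is neutral, so the acyl ketal lactone is not exposed to aqueous base.

Step 9
Reactants: 16 5-methoxyresorcinol
Product: 17 3-methoxy-5-(methoxymethoxy)phenol
Conditions: MOMCl (1.0 equiv), i-Pr2NEt, THF/CH2Cl2, 0 °C
Reagents that add atoms: chloromethyl methyl ether, COCCl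
Why: Williamson-type etherification of a symmetric diphenol with one equivalent of electrophile should give the mono-MOM ether as the main component of a statistical mixture, from which unreacted diol is recovered.

Step 10
Reactants: 17 3-methoxy-5-(methoxymethoxy)phenol
Product: 18 3-methoxy-5-(methoxymethoxy)phenyl isopropylcarbamate
Conditions: i-PrNCO, Et3N (cat.), CH2Cl2, rt
Reagents that add atoms: isopropyl isocyanate, CC(C)N=C=O
Why: Base-catalysed addition of the phenol to the isocyanate installs a carbamate that is a strong ortho-director and can later be removed under mild base.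

Step 11
Reactants: 18 3-methoxy-5-(methoxymethoxy)phenyl isopropylcarbamate
Product: 22 5-methoxy-3-(methoxymethoxy)-2-(trimethylsilyl)phenyl isopropylcarbamate, via N-silyl carbamate 19 (not isolated), via aryllithium 20 (not isolated), via bis-silyl carbamate 21 (not isolated)
Conditions: TMSOTf, TMEDA, Et2O, 0 °C → rt; n-BuLi, −78 °C; TMSCl; aq. NH4Cl
Reagents that add atoms: chlorotrimethylsilane, C[Si](C)(C)Cl; trimethylsilyl triflate, C[Si](C)(C)OS(=O)(=O)C(F)(F)F (N-silyl group of 19–21 only); butyllithium, [Li]CCCC (lithium of 20 only)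
Why: Directed ortho-metalation, in which the carbamate (N-silylated in the flask so that it survives butyllithium) and the MOM ether together direct lithiation to the carbon between them in preference to the site beside the weaker methoxy director, after which TMSCl traps the aryllithium and the N-silyl group is lost on work-up.

Step 12
Reactants: 22 the ortho-silyl carbamate
Product: 24 5-methoxy-3-(methoxymethoxy)-2-(trimethylsilyl)phenyl trifluoromethanesulfonate, via ortho-silyl phenol 23 (not isolated)
Conditions: DBU, Et2NH, MeCN, 40 °C; then PhNTf2, rt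
Reagents that add atoms: N-phenylbis(trifluoromethanesulfonimide), O=S(=O)(N(c1ccccc1)S(=O)(=O)C(F)(F)F)C(F)(F)F
Why: E1cB cleavage of the N-monoalkyl carbamate (the isocyanate is scavenged by diethylamine) frees the phenoxide under conditions that spare the aryl–silicon bond, and sulfonylation in the same flask gives the ortho-silylaryl triflate.

Step 13
Reactants: 15 ring B phenol; 24 the silyl triflate; 25 carbon dioxide
Product: 30 2-{[(3S,6'R)-8-(benzyloxy)-6-(methoxymethoxy)-6'-methyl-1-oxospiro[isochromane-3,2'-oxan]-5-yl]oxy}-4-methoxy-6-(methoxymethoxy)benzoic acid (seco acid), via potassium phenoxide 26 (not isolated), via aryne 27 (not isolated), via aryl anion 28 (not isolated), via potassium carboxylate 29 (not isolated)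
Conditions: KH, THF, 0 °C; then KF, 18-crown-6, CO2 (1 atm), 24 (1.3 equiv) added over 6 h, 0 °C → rt; aq. KHSO4, 0 °C
Reagents that add atoms: potassium hydride, [K+].[H-] (potassium of 26, 28 and 29 only)
Why: Proposed new method: fluoride attack on silicon with loss of triflate gives aryne 27, the crown-ether-separated phenoxide 26 adds to a5 (the aryne carbon remote from the a1 methoxymethoxy group), and the resulting a6 aryl anion 28, which has no ortho leaving group and no proton donor in the dry medium, is captured by CO2 as carboxylate 29. The closest known reaction types are the three-component coupling of arynes with amine nucleophiles and CO2 and the fluoride-mediated O-arylation of phenols by ortho-silylaryl triflates; a phenoxide as the nucleophile in the CO2-trapping manifold is the untested part. No ring is closed and no stereocentre is formed, and the spiro acyl ketal is a spectator under these non-acidic conditions. The step needs oxygen on a5 and carbon on a6, which the inductive distortion of the aryne by the a1 oxygen and the lower steric demand at a5 should secure. It also needs carboxylation to outrun protonation, which is addressed by forming the phenoxide with KH (H2 as the only by-product), avoiding acetonitrile and keeping the aryne concentration low under a CO2 atmosphere. Reversible capture of 26 by CO2 as an aryl carbonate should be tolerable because the free phenoxide is by far the better nucleophile toward the aryne, and ring B has no free ortho or para carbon for C-carboxylation.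

Step 14
Reactants: 30 the seco acid
Product: 31 2-{[(3S,6'R)-8-(benzyloxy)-6-hydroxy-6'-methyl-1-oxospiro[isochromane-3,2'-oxan]-5-yl]oxy}-6-hydroxy-4-methoxybenzoic acid
Conditions: NaHSO4·SiO2, CH2Cl2, rt
Reagents that add atoms: none
Why: Acid-catalysed acetal cleavage removes both aryl MOM ethers on a solid acid in a non-nucleophilic solvent, where the benzyl ether is stable and the acyl ketal, if it ionises, can only re-close to the same favoured spiro epimer.

Step 15
Reactants: 31 the dihydroxy acid
Product: 32 depsidone phenol (dibenzo[b,e][1,4]dioxepin-11-one with free a1 hydroxyl, a3 OMe, b3 benzyloxy group and the (S)-spiro, (R)-methyl tetrahydropyran lactone on b4/b5)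
Conditions: DCC, DMAP (cat.), CH2Cl2 (high dilution), 0 °C → rt
Reagents that add atoms: none
Why: Carbodiimide activation of the acid and lactonisation by the b1 phenol, the only hydroxyl that can reach the activated carbonyl intramolecularly, should close the seven-membered depsidone ring.

Step 16
Reactants: 32 the depsidone phenol
Product: 33 depsidone a1 triflate
Conditions: Tf2O, pyridine, CH2Cl2, 0 °C
Reagents that add atoms: trifluoromethanesulfonic anhydride, O=S(=O)(OS(=O)(=O)C(F)(F)F)C(F)(F)F
Why: O-sulfonylation of the only free phenol turns the a1 oxygen that steered the aryne into a cross-coupling handle.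

Step 17
Reactants: 34 heptan-2-one
Product: 36 tributyl(2-oxoheptyl)stannane (in equilibrium with its O-stannyl enol form), via lithium enolate 35 (not isolated)
Conditions: LDA, THF, −78 °C; Bu3SnCl, −78 °C → rt
Reagents that add atoms: tributyltin chloride, CCCC[Sn](Cl)(CCCC)CCCC; lithium diisopropylamide, [Li]N(C(C)C)C(C)C (lithium of 35 only)
Why: Kinetic deprotonation at the methyl group and stannylation of the enolate give the terminal tin enolate, the only isomer that takes part in the following coupling.

Step 18
Reactants: 33 depsidone a1 triflate; 36 tributyl(2-oxoheptyl)stannane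
Product: 37 O-benzyl ether of the target (2-oxoheptyl chain on a1, benzyloxy group on b3)
Conditions: PdCl2[P(o-tol)3]2 (cat.), LiCl, dioxane, 90 °C
Reagents that add atoms: none
Why: Kosugi–Migita–Stille arylation of a tin enolate joins a1 to the enolate CH2 under neutral conditions that the depsidone ester and the acyl ketal tolerate, with chloride as the usual additive for aryl triflates.

Step 19
Reactants: 37 O-benzyl ether of the target
Product: 38 CNP0301127.1 (target)
Conditions: H2 (1 atm), 10% Pd/C, EtOAc, rt
Reagents that add atoms: none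
Why: Hydrogenolysis of the benzyl ether frees the b3 phenol, while the aliphatic ketone, the aryl ester, the diaryl ether and the acyl ketal are not reduced under these conditions.

**Compound list**

1 | (R)-propylene oxide | C[C@@H]1CO1 | starting material
2 | ethyl propiolate | CCOC(=O)C#C | starting material
3 | ethyl 3-lithioprop-2-ynoate (lithium acetylide) | CCOC(=O)C#C[Li] | intermediate (not isolated)
4 | ethyl (R)-5-hydroxyhex-2-ynoate | CCOC(=O)C#CC[C@@H](C)O | intermediate
5 | ethyl (R)-5-hydroxyhexanoate | CCOC(=O)CCC[C@@H](C)O | intermediate (not isolated)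
6 | (R)-6-methyltetrahydro-2H-pyran-2-one | C[C@@H]1CCCC(=O)O1 | intermediate
7 | methyl orsellinate | COC(=O)c1c(C)cc(O)cc1O | starting material
8 | methyl 2-hydroxy-4-(methoxymethoxy)-6-methylbenzoate | COC(=O)c1c(C)cc(OCOC)cc1O | intermediate
9 | methyl 2-(benzyloxy)-4-(methoxymethoxy)-6-methylbenzoate | COC(=O)c1c(C)cc(OCOC)cc1OCc1ccccc1 | intermediate
10 | methyl 2-(benzyloxy)-6-(lithiomethyl)-4-(methoxymethoxy)benzoate (lithiated toluate) | COC(=O)c1c(C[Li])cc(OCOC)cc1OCc1ccccc1 | intermediate (not isolated)
11 | methyl 2-(benzyloxy)-6-[(6R)-6-hydroxy-2-oxoheptyl]-4-(methoxymethoxy)benzoate | COC(=O)c1c(CC(=O)CCC[C@@H](C)O)cc(OCOC)cc1OCc1ccccc1 | intermediate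
12 | (3S,6'R)-8-(benzyloxy)-6-(methoxymethoxy)-6'-methylspiro[isochromane-3,2'-oxan]-1-one | COCOc1cc(OCc2ccccc2)c2c(c1)C[C@]1(CCC[C@@H](C)O1)OC2=O | intermediate
13 | (3S,6'R)-8-(benzyloxy)-5-bromo-6-(methoxymethoxy)-6'-methylspiro[isochromane-3,2'-oxan]-1-one | COCOc1cc(OCc2ccccc2)c2c(c1Br)C[C@]1(CCC[C@@H](C)O1)OC2=O | intermediate
14 | (3S,6'R)-8-(benzyloxy)-6-(methoxymethoxy)-6'-methyl-5-(4,4,5,5-tetramethyl-1,3,2-dioxaborolan-2-yl)spiro[isochromane-3,2'-oxan]-1-one | COCOc1cc(OCc2ccccc2)c2c(c1B1OC(C)(C)C(C)(C)O1)C[C@]1(CCC[C@@H](C)O1)OC2=O | intermediate (not isolated)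
15 | (3S,6'R)-8-(benzyloxy)-5-hydroxy-6-(methoxymethoxy)-6'-methylspiro[isochromane-3,2'-oxan]-1-one (ring B phenol) | Oc1c(OCOC)cc(OCc2ccccc2)c2c1C[C@]1(CCC[C@@H](C)O1)OC2=O | intermediate
16 | 5-methoxyresorcinol | COc1cc(O)cc(O)c1 | starting material
17 | 3-methoxy-5-(methoxymethoxy)phenol | COCOc1cc(O)cc(OC)c1 | intermediate
18 | 3-methoxy-5-(methoxymethoxy)phenyl isopropylcarbamate | COCOc1cc(OC)cc(OC(=O)NC(C)C)c1 | intermediate
19 | 3-methoxy-5-(methoxymethoxy)phenyl N-isopropyl-N-(trimethylsilyl)carbamate | COCOc1cc(OC)cc(OC(=O)N(C(C)C)[Si](C)(C)C)c1 | intermediate (not isolated)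
20 | 2-lithio-5-methoxy-3-(methoxymethoxy)phenyl N-isopropyl-N-(trimethylsilyl)carbamate | COCOc1cc(OC)cc(OC(=O)N(C(C)C)[Si](C)(C)C)c1[Li] | intermediate (not isolated)
21 | 5-methoxy-3-(methoxymethoxy)-2-(trimethylsilyl)phenyl N-isopropyl-N-(trimethylsilyl)carbamate | COCOc1cc(OC)cc(OC(=O)N(C(C)C)[Si](C)(C)C)c1[Si](C)(C)C | intermediate (not isolated)
22 | 5-methoxy-3-(methoxymethoxy)-2-(trimethylsilyl)phenyl isopropylcarbamate | COCOc1cc(OC)cc(OC(=O)NC(C)C)c1[Si](C)(C)C | intermediate
23 | 5-methoxy-3-(methoxymethoxy)-2-(trimethylsilyl)phenol | COCOc1cc(OC)cc(O)c1[Si](C)(C)C | intermediate (not isolated)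
24 | 5-methoxy-3-(methoxymethoxy)-2-(trimethylsilyl)phenyl trifluoromethanesulfonate | C[Si](C)(C)c1c(OCOC)cc(OC)cc1OS(=O)(=O)C(F)(F)F | intermediate
25 | carbon dioxide | O=C=O | starting material
26 | potassium salt of ring B phenol 15 | [K+].[O-]c1c(OCOC)cc(OCc2ccccc2)c2c1C[C@]1(CCC[C@@H](C)O1)OC2=O | intermediate (not isolated)
27 | 5-methoxy-3-(methoxymethoxy)benzyne | COCOC1=CC(OC)=CC#C1 | intermediate (not isolated)
28 | a6-potassio diaryl ether (aryl anion ortho to the MOM ether and the new aryloxy group) | COCOc1cc(OC)cc(Oc2c(OCOC)cc(OCc3ccccc3)c3c2C[C@]2(CCC[C@@H](C)O2)OC3=O)[c-]1.[K+] | intermediate (not isolated)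
29 | potassium salt of seco acid 30 | COCOc1cc(OC)cc(Oc2c(OCOC)cc(OCc3ccccc3)c3c2C[C@]2(CCC[C@@H](C)O2)OC3=O)c1C(=O)[O-].[K+] | intermediate (not isolated)
30 | 2-{[(3S,6'R)-8-(benzyloxy)-6-(methoxymethoxy)-6'-methyl-1-oxospiro[isochromane-3,2'-oxan]-5-yl]oxy}-4-methoxy-6-(methoxymethoxy)benzoic acid | COCOc1cc(OC)cc(Oc2c(OCOC)cc(OCc3ccccc3)c3c2C[C@]2(CCC[C@@H](C)O2)OC3=O)c1C(=O)O | intermediate
31 | 2-{[(3S,6'R)-8-(benzyloxy)-6-hydroxy-6'-methyl-1-oxospiro[isochromane-3,2'-oxan]-5-yl]oxy}-6-hydroxy-4-methoxybenzoic acid | OC(=O)c1c(O)cc(OC)cc1Oc1c(O)cc(OCc2ccccc2)c2c1C[C@]1(CCC[C@@H](C)O1)OC2=O | intermediate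
32 | depsidone phenol (a1 OH, a3 OMe, b3 OBn, spiro lactone on b4/b5) | Oc1cc(OC)cc2c1C(=O)Oc1cc(OCc3ccccc3)c3c(c1O2)C[C@]1(CCC[C@@H](C)O1)OC3=O | intermediate
33 | depsidone a1 triflate | O=S(=O)(Oc1cc(OC)cc2c1C(=O)Oc1cc(OCc3ccccc3)c3c(c1O2)C[C@]1(CCC[C@@H](C)O1)OC3=O)C(F)(F)F | intermediate
34 | heptan-2-one | CCCCCC(C)=O | starting material
35 | lithium hept-1-en-2-olate | [Li]OC(=C)CCCCC | intermediate (not isolated)
36 | tributyl(2-oxoheptyl)stannane | CCCCCC(=O)C[Sn](CCCC)(CCCC)CCCC | intermediate
37 | O-benzyl ether of the target | CCCCCC(=O)Cc1cc(OC)cc2c1C(=O)Oc1cc(OCc3ccccc3)c3c(c1O2)C[C@]1(CCC[C@@H](C)O1)OC3=O | intermediate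
38 | CNP0301127.1 | CCCCCC(=O)Cc1cc(OC)cc2c1C(=O)Oc1cc(O)c3c(c1O2)C[C@]1(CCC[C@@H](C)O1)OC3=O | target

**Step count and risks**

Total step count: 19. Longest linear sequence: 12 steps (methyl orsellinate 7 to the target 38 through steps 3–8, 13–16, 18 and 19).

Steps most likely to fail:

1. Step 13 (three-component aryne coupling). The aryl anion may be protonated before it meets CO2, which would give the simple diaryl ether. The phenoxide may be held back as its aryl carbonate so that the aryne is lost to other pathways. The product carboxylate may add to a second aryne. Fallback with known chemistry, setting out from 15 and coming back at 30: commercial 2-fluoro-4,6-dimethoxybenzaldehyde is demethylated with BCl3 (CH2Cl2, −78 → 0 °C) at the methoxy group ortho to the formyl group to give 2-fluoro-6-hydroxy-4-methoxybenzaldehyde F1. Protection (MOMCl, i-Pr2NEt, CH2Cl2) gives 2-fluoro-4-methoxy-6-(methoxymethoxy)benzaldehyde F2. Nucleophilic aromatic substitution of its fluoride by phenol 15 (K2CO3, DMF, 80 °C) should give the diaryl ether aldehyde F3, and Pinnick oxidation (NaClO2, NaH2PO4, 2-methyl-2-butene, t-BuOH/H2O) would deliver seco acid 30.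

2. Step 18 (tin enolate coupling). Transmetalation and reductive elimination at the arylpalladium beside the depsidone carbonyl may be slow, so that reduction or hydrolysis of the triflate and decay of the moisture-sensitive tin enolate take over. Fallback, setting out from 33 and coming back at 37: Suzuki–Miyaura coupling of 33 with commercial (E)-hept-1-enylboronic acid pinacol ester (Pd(dppf)Cl2, CsF, dioxane, 80 °C, no water) should give the (E)-hept-1-enyl depsidone F4. Epoxidation (mCPBA, NaHCO3, CH2Cl2, 0 °C) gives the trans epoxide F5 as a mixture of two diastereomers. A Meinwald-type isomerisation catalysed by Pd(OAc)2/PBu3 (t-BuOH, reflux), which opens the benzylic C–O bond and shifts hydride, would give the benzyl ketone 37.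

3. Step 6 (spirolactonisation). The hemiketal may dehydrate toward the isocoumarin, and acyl transfer at the di-ortho-substituted methyl ester may be slow, with loss of the MOM ether on long acid exposure. Fallback, setting out from 9 (with lactone 6) and coming back at 12: saponification of 9 (KOH, DMSO/H2O, 90 °C) gives 2-(benzyloxy)-4-(methoxymethoxy)-6-methylbenzoic acid F6. Its dianion (LDA, 2.2 equiv, THF, −78 → 0 °C) is acylated with 6 at −78 °C to give, after mild acidification, 2-(benzyloxy)-6-[(6R)-6-hydroxy-2-oxoheptyl]-4-(methoxymethoxy)benzoic acid F7. Here the ring closes by simple condensation of the free acid with the hemiketal (PPTS cat., 4 Å MS, CH2Cl2, rt), with no acyl transfer at a hindered ester, to give 12 as the same thermodynamic spiro epimer.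

**Further compounds**

F1 | step 13 | 2-fluoro-6-hydroxy-4-methoxybenzaldehyde | O=Cc1c(O)cc(OC)cc1F
F2 | step 13 | 2-fluoro-4-methoxy-6-(methoxymethoxy)benzaldehyde | COCOc1cc(OC)cc(F)c1C=O
F3 | step 13 | 2-{[(3S,6'R)-8-(benzyloxy)-6-(methoxymethoxy)-6'-methyl-1-oxospiro[isochromane-3,2'-oxan]-5-yl]oxy}-4-methoxy-6-(methoxymethoxy)benzaldehyde | COCOc1cc(OC)cc(Oc2c(OCOC)cc(OCc3ccccc3)c3c2C[C@]2(CCC[C@@H](C)O2)OC3=O)c1C=O
F4 | step 18 | (E)-hept-1-enyl depsidone (alkene on a1, benzyloxy group on b3) | CCCCC/C=C/c1cc(OC)cc2c1C(=O)Oc1cc(OCc3ccccc3)c3c(c1O2)C[C@]1(CCC[C@@H](C)O1)OC3=O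
F5 | step 18 | trans-(3-pentyloxiran-2-yl) depsidone (both epoxide diastereomers) | CCCCCC1OC1c1cc(OC)cc2c1C(=O)Oc1cc(OCc3ccccc3)c3c(c1O2)C[C@]1(CCC[C@@H](C)O1)OC3=O
F6 | step 6 | 2-(benzyloxy)-4-(methoxymethoxy)-6-methylbenzoic acid | Cc1cc(OCOC)cc(OCc2ccccc2)c1C(=O)O
F7 | step 6 | 2-(benzyloxy)-6-[(6R)-6-hydroxy-2-oxoheptyl]-4-(methoxymethoxy)benzoic acid | OC(=O)c1c(CC(=O)CCC[C@@H](C)O)cc(OCOC)cc1OCc1ccccc1
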